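**Retrosynthetic overview**
- Gardenin A ⇐ 5,6,7,8,3',4',5'-heptamethoxyflavone, by chelation-directed cleavage of the peri C5–OMe only (last step).
- Heptamethoxyflavone ⇐ 2'-hydroxychalcone, by oxidative O1–C2 ring closure (I2/DMSO).
- Chalcone ⇐ 2'-hydroxy-3',4',5',6'-tetramethoxyacetophenone + 3,4,5-trimethoxybenzaldehyde (Claisen–Schmidt, forms the future C2–C3 bond).
- Ring order: the A and B rings are bought fully oxygenated; the γ-pyrone C ring is the only ring formed (step 2).

Assumption: Gardenin A has no stereocentre, so the "single enantiomer" is the achiral compound itself; acetophenone 1 (CAS 3162-28-5) and aldehyde 2 are taken as catalogue compounds.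

**Step 1**
Reactants: 1 1-(2-hydroxy-3,4,5,6-tetramethoxyphenyl)ethan-1-one; 2 3,4,5-trimethoxybenzaldehyde
Product: 4 (E)-1-(2-hydroxy-3,4,5,6-tetramethoxyphenyl)-3-(3,4,5-trimethoxyphenyl)prop-2-en-1-one, via β-hydroxy ketone 3 (not isolated)
Conditions: KOH (50% aq, 5 equiv), EtOH, rt, 48 h; then 1 M HCl, 0 °C
Reagents that add atoms: none
Why: Claisen–Schmidt (crossed aldol) condensation in which the methyl ketone is the only enolisable partner, and aldol 3 dehydrates (E1cB) to the thermodynamically favoured E-enone, so no stereocentre remains; any chalcone that closes to flavanone 5 is still converted to 6 in step 2.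

**Step 2**
Reactants: 4 (E)-1-(2-hydroxy-3,4,5,6-tetramethoxyphenyl)-3-(3,4,5-trimethoxyphenyl)prop-2-en-1-one
Product: 6 5,6,7,8-tetramethoxy-2-(3,4,5-trimethoxyphenyl)-4H-chromen-4-one, via flavanone 5 (not isolated)
Conditions: I2 (10 mol %), DMSO, 130 °C, 3 h
Reagents that add atoms: none
Why: Iodine/DMSO oxidative cyclisation, in which oxa-Michael closure of the 2'-OH gives flavanone 5 and iodine-mediated dehydrogenation (α-iodination, loss of HI, DMSO re-oxidising HI to I2) gives the γ-pyrone, destroying the racemic C2 centre of 5.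

**Step 3**
Reactants: 6 5,6,7,8-tetramethoxy-2-(3,4,5-trimethoxyphenyl)-4H-chromen-4-one
Product: 8 Gardenin A (5-hydroxy-6,7,8-trimethoxy-2-(3,4,5-trimethoxyphenyl)-4H-chromen-4-one), via dichloroboron chelate 7 (not isolated)
Conditions: BCl3 (1 M in CH2Cl2, 1.5 equiv), CH2Cl2, −20 → 0 °C, 1 h; then H2O
Reagents that add atoms: none
Why: Chelation-controlled Lewis-acid ether cleavage, in which BCl3 bridges the C4 carbonyl and the peri 5-OMe so chloride removes only that methyl (SN2 at CH3), the other six methoxy groups having no chelating neighbour at ≤0 °C, and water hydrolyses borate 7 to the hydrogen-bonded 5-OH.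

**Compound list**
1 | 1-(2-hydroxy-3,4,5,6-tetramethoxyphenyl)ethan-1-one (2'-hydroxy-3',4',5',6'-tetramethoxyacetophenone) | CC(=O)c1c(O)c(OC)c(OC)c(OC)c1OC | starting material
2 | 3,4,5-trimethoxybenzaldehyde | COc1cc(C=O)cc(OC)c1OC | starting material
3 | 3-hydroxy-1-(2-hydroxy-3,4,5,6-tetramethoxyphenyl)-3-(3,4,5-trimethoxyphenyl)propan-1-one (racemic aldol adduct) | COc1cc(C(O)CC(=O)c2c(O)c(OC)c(OC)c(OC)c2OC)cc(OC)c1OC | intermediate
4 | (E)-1-(2-hydroxy-3,4,5,6-tetramethoxyphenyl)-3-(3,4,5-trimethoxyphenyl)prop-2-en-1-one | COc1cc(/C=C/C(=O)c2c(O)c(OC)c(OC)c(OC)c2OC)cc(OC)c1OC | intermediate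
5 | 5,6,7,8-tetramethoxy-2-(3,4,5-trimethoxyphenyl)chroman-4-one (racemic flavanone) | COc1cc(C2CC(=O)c3c(OC)c(OC)c(OC)c(OC)c3O2)cc(OC)c1OC | intermediate
6 | 5,6,7,8-tetramethoxy-2-(3,4,5-trimethoxyphenyl)-4H-chromen-4-one (5,6,7,8,3',4',5'-heptamethoxyflavone) | COc1cc(-c2cc(=O)c3c(OC)c(OC)c(OC)c(OC)c3o2)cc(OC)c1OC | intermediate
7 | 5-(dichloroboryloxy)-6,7,8-trimethoxy-2-(3,4,5-trimethoxyphenyl)-4H-chromen-4-one (boron chelate) | COc1cc(-c2cc(=O)c3c(OB(Cl)Cl)c(OC)c(OC)c(OC)c3o2)cc(OC)c1OC | intermediate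
8 | Gardenin A, 5-hydroxy-6,7,8-trimethoxy-2-(3,4,5-trimethoxyphenyl)-4H-chromen-4-one (achiral) | COc1cc(-c2cc(=O)c3c(O)c(OC)c(OC)c(OC)c3o2)cc(OC)c1OC | target

**Total step count:** 3
**Longest linear sequence:** 3 steps (1 → 4 → 6 → 8)

**Steps most likely to fail, with fallbacks**

Step 3 (over-demethylation at 6-OMe or 4'-OMe, or incomplete reaction). The fallback moves the demethylation to the start, where no competing trimethoxyaryl ring is present, and sets out from 1. BCl3 (2.5 equiv, CH2Cl2, 0 °C) cleaves the only ketone-ortho methyl ether of 1 to give the symmetric 1-(2,6-dihydroxy-3,4,5-trimethoxyphenyl)ethan-1-one F3. Claisen–Schmidt condensation of this with 2 (KOH, EtOH) gives (E)-1-(2,6-dihydroxy-3,4,5-trimethoxyphenyl)-3-(3,4,5-trimethoxyphenyl)prop-2-en-1-one F4. I2/DMSO then closes either of the two equivalent hydroxyls and leaves the other as the free 5-OH, so the route comes back directly at 8.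

Step 1 (sluggish condensation of the hindered, electron-rich hexasubstituted acetophenone). The fallback replaces the aldol disconnection by a Baker–Venkataraman sequence and sets out from 1. O-Acylation with 3,4,5-trimethoxybenzoyl chloride (pyridine, cat. DMAP) gives 2-acetyl-3,4,5,6-tetramethoxyphenyl 3,4,5-trimethoxybenzoate F1. Base-induced 1,5-acyl transfer (KOH, pyridine, 50 °C) gives 1-(2-hydroxy-3,4,5,6-tetramethoxyphenyl)-3-(3,4,5-trimethoxyphenyl)propane-1,3-dione F2. Cyclodehydration (cat. H2SO4, AcOH, 100 °C) brings the route back at 6, bypassing 4 and step 2.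

Step 2 (ring iodination of the trimethoxyphenyl group, or premature partial 5-O-demethylation by HI; the latter only produces 8 early and is harmless). The fallback separates ring closure from oxidation and avoids halogen altogether, setting out from 4. Oxa-Michael cyclisation (NaOAc, EtOH, reflux) gives flavanone 5, which is isolated. Dehydrogenation of 5 with DDQ (dioxane, reflux) brings the route back at 6.

**Further compounds**
F1 | step 1 | 2-acetyl-3,4,5,6-tetramethoxyphenyl 3,4,5-trimethoxybenzoate | CC(=O)c1c(OC(=O)c2cc(OC)c(OC)c(OC)c2)c(OC)c(OC)c(OC)c1OC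
F2 | step 1 | 1-(2-hydroxy-3,4,5,6-tetramethoxyphenyl)-3-(3,4,5-trimethoxyphenyl)propane-1,3-dione | COc1cc(C(=O)CC(=O)c2c(O)c(OC)c(OC)c(OC)c2OC)cc(OC)c1OC
F0 | step 2 | none | none
F3 | step 3 | 1-(2,6-dihydroxy-3,4,5-trimethoxyphenyl)ethan-1-one | CC(=O)c1c(O)c(OC)c(OC)c(OC)c1O
F4 | step 3 | (E)-1-(2,6-dihydroxy-3,4,5-trimethoxyphenyl)-3-(3,4,5-trimethoxyphenyl)prop-2-en-1-one | COc1cc(/C=C/C(=O)c2c(O)c(OC)c(OC)c(OC)c2O)cc(OC)c1OC
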